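**Plan**
- Retrosynthesis: re-close the C1-carboxyl/O5 lactone and acetylate the three phenols; cut the C(=O)–Cα bond of the O4 p-coumaroyl ester (giving an O4 hydrogen oxalate and 4-acetoxystyrene); then cut the O4–oxalyl bond and the O3–caffeoyl ester bond.
- Forward: (−)-quinic acid is closed to the 1,5-lactone, the only ring made and a temporary one. The equatorial O3 takes the diacetylcaffeoyl group and the axial O4 takes an oxalyl unit. Anodic decarboxylation joins the O4–C(=O) carbon to the vinyl CH2 of 4-acetoxystyrene, and aqueous acid opens the lactone and frees the phenols.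
- Enabling feature: the O4-bound carbonyl carbon sits next to a 4-oxygenated styryl unit. As an alkoxycarbonyl radical it adds to the styrene terminus, and the benzylic Cβ carries the radical/cation that collapses to the conjugated E-alkene. The 6-oxabicyclo[3.2.1]octan-7-one ring fixes O3 equatorial and O4 axial and hides O5 and the CO2H.
- Stereochemistry: C1, C3, C4 and C5 are bought with (−)-quinic acid and no bond to them is broken. The caffeoyl E-alkene comes from caffeic acid; the coumaroyl E-alkene comes from the thermodynamically controlled elimination in the key step.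

Key step: step 6

Remark: the target is read as 3-O-caffeoyl-4-O-p-coumaroyl-(−)-quinic acid (O3 and O4 cis; O5 trans to O4 and cis to the C1 carboxyl). Quinic acid numbering is used throughout.

**Step 1**
Reactants: 1 (−)-quinic acid
Product: 2 1,5-quinide [(1S,3R,4R,5R)-1,3,4-trihydroxy-6-oxabicyclo[3.2.1]octan-7-one; lactone between the C1 carboxyl and O5]
Conditions: p-TsOH·H2O (cat.), toluene/DMF, reflux, Dean–Stark
Reagents that add atoms: none
Why: Acid-catalysed lactonisation with azeotropic removal of water; only O5 is cis to the C1 carboxyl (1,3-diaxial in the flipped chair), so the γ-lactone closes there and no stereocentre is touched.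

**Step 2**
Reactants: 3 caffeic acid [(E)-3,4-dihydroxycinnamic acid]
Product: 4 (E)-3,4-diacetoxycinnamic acid
Conditions: Ac2O, pyridine, DMAP (cat.), rt; then aq. HCl work-up
Reagents that add atoms: acetic anhydride, CC(=O)OC(C)=O
Why: Base-catalysed O-acetylation of both phenols, any mixed anhydride at the carboxyl being hydrolysed on acidic work-up; the E-alkene is untouched.

**Step 3**
Reactants: 4 (E)-3,4-diacetoxycinnamic acid
Product: 5 (E)-3,4-diacetoxycinnamoyl chloride
Conditions: (COCl)2, DMF (cat.), CH2Cl2, 0 °C to rt
Reagents that add atoms: oxalyl chloride, ClC(=O)C(=O)Cl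
Why: DMF-catalysed (Vilsmeier-type) conversion of a carboxylic acid to its acid chloride, to which the aryl acetates and the E-alkene are inert.

**Step 4**
Reactants: 2 1,5-quinide; 5 (E)-3,4-diacetoxycinnamoyl chloride (1.0 equiv, slow addition)
Product: 6 3-O-[(E)-3,4-diacetoxycinnamoyl]-1,5-quinide (ester on the equatorial O3; tertiary 1-OH and axial 4-OH free; ring stereocentres as in 2)
Conditions: pyridine/CH2Cl2, −20 to 0 °C
Reagents that add atoms: none
Why: Regioselective acylation with an acid chloride/pyridine, in which the equatorial secondary 3-OH of the lactone-locked chair should react before the axial, doubly flanked 4-OH and the tertiary 1-OH; no stereocentre is formed.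

**Step 5**
Reactants: 6 3-O-[(E)-3,4-diacetoxycinnamoyl]-1,5-quinide
Product: 8 3-O-[(E)-3,4-diacetoxycinnamoyl]-1,5-quinide 4-O-(hydrogen oxalate) (O4–C(=O)–CO2H), via 3-O-[(E)-3,4-diacetoxycinnamoyl]-4-O-(chlorooxalyl)-1,5-quinide 7 (not isolated)
Conditions: 6 added to (COCl)2 (2 equiv), THF, −40 to −10 °C; then H2O/THF, 0 °C
Reagents that add atoms: oxalyl chloride, ClC(=O)C(=O)Cl; water, O
Why: Half-oxalate formation (O-acylation by oxalyl chloride, then hydrolysis of the chlorooxoacetate), in which the small, very reactive reagent should reach the hindered secondary 4-OH while the tertiary 1-OH, deactivated by the adjacent lactone carbonyl, reacts much more slowly at low temperature.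

**Step 6**
Reactants: 8 3-O-[(E)-3,4-diacetoxycinnamoyl]-1,5-quinide 4-O-(hydrogen oxalate); 9 4-acetoxystyrene (4-vinylphenyl acetate, 4 equiv)
Product: 10 4-O-[(E)-4-acetoxycinnamoyl]-3-O-[(E)-3,4-diacetoxycinnamoyl]-1,5-quinide
Conditions: graphite(+)/Pt(−), undivided cell, constant current (ca. 2.5 F/mol), 2,4,6-collidine (1.5 equiv), n-Bu4NBF4, MeCN, rt
Reagents that add atoms: none
Why: Proposed new method: anodic oxidation of the oxalate carboxylate of 8 (Kolbe/Hofer–Moest type) should give an acyloxy radical that loses CO2 to the O4–C(=O)• alkoxycarbonyl radical, which adds to the terminal CH2 of 9 and so forms the C(=O)–Cα bond. The benzylic Cβ radical is much easier to oxidise than the carboxylate and should be taken to the cation at the anode (radical–polar crossover), collidine then removing the acidic α-proton while H2 leaves at the cathode. The closest known reaction types are the persulfate-, silver- or photoredox-driven decarboxylative alkoxycarbonylation of alkenes and heteroarenes with oxalic acid monoesters, and the anodic radical addition–oxidation–elimination of styrenes (for example to vinyl sulfones). No ring is closed and no stereocentre is formed; the E geometry is set by the thermodynamically controlled E1 loss of the α-proton from the freely rotating benzylic cation, giving the aryl-conjugated enoate. The step needs addition to outrun loss of CO2 from the alkoxycarbonyl radical (secured by the secondary, non-stabilised C4 and the excess of 9), attack on the monosubstituted styrene and not on the 1,2-disubstituted electron-poor caffeate alkene (secured by sterics and by the unfavourable 7-membered cyclisation through two Z-esters), and oxidation of the carboxylate before the arenes (secured by the acetates on all phenols). The nearly neutral medium also keeps the O3 and O4 esters from migrating.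

**Step 7**
Reactants: 10 4-O-[(E)-4-acetoxycinnamoyl]-3-O-[(E)-3,4-diacetoxycinnamoyl]-1,5-quinide
Product: 11 3-O-[(E)-caffeoyl]-4-O-[(E)-p-coumaroyl]-(−)-quinic acid (target)
Conditions: 2 M aq. HCl/THF (1:3), rt, several days
Reagents that add atoms: water, O
Why: Acid-catalysed ester hydrolysis should cleave the three activated aryl acetates and open the strained bicyclic γ-lactone, while the two hindered, conjugated secondary cinnamate esters hydrolyse far more slowly and the acidic medium suppresses acyl migration; all stereocentres are retained.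

**Compound list**
1 | (−)-quinic acid | O[C@H]1[C@H](O)C[C@](O)(C(=O)O)C[C@H]1O | starting material
2 | 1,5-quinide (quinic acid 1,5-lactone) | O[C@H]1[C@H]2C[C@](O)(C(=O)O2)C[C@H]1O | intermediate
3 | caffeic acid | O=C(O)/C=C/c1ccc(O)c(O)c1 | starting material
4 | (E)-3,4-diacetoxycinnamic acid | CC(=O)Oc1ccc(/C=C/C(=O)O)cc1OC(C)=O | intermediate
5 | (E)-3,4-diacetoxycinnamoyl chloride | CC(=O)Oc1ccc(/C=C/C(=O)Cl)cc1OC(C)=O | intermediate
6 | 3-O-[(E)-3,4-diacetoxycinnamoyl]-1,5-quinide | O[C@H]1[C@H]2C[C@](O)(C(=O)O2)C[C@H]1OC(=O)/C=C/c1ccc(OC(C)=O)c(OC(C)=O)c1 | intermediate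
7 | 3-O-[(E)-3,4-diacetoxycinnamoyl]-4-O-(chlorooxalyl)-1,5-quinide | O=C(Cl)C(=O)O[C@H]1[C@H]2C[C@](O)(C(=O)O2)C[C@H]1OC(=O)/C=C/c1ccc(OC(C)=O)c(OC(C)=O)c1 | intermediate
8 | 3-O-[(E)-3,4-diacetoxycinnamoyl]-1,5-quinide 4-O-(hydrogen oxalate) | O=C(O)C(=O)O[C@H]1[C@H]2C[C@](O)(C(=O)O2)C[C@H]1OC(=O)/C=C/c1ccc(OC(C)=O)c(OC(C)=O)c1 | intermediate
9 | 4-acetoxystyrene | CC(=O)Oc1ccc(C=C)cc1 | starting material
10 | 4-O-[(E)-4-acetoxycinnamoyl]-3-O-[(E)-3,4-diacetoxycinnamoyl]-1,5-quinide | O=C(/C=C/c1ccc(OC(C)=O)cc1)O[C@H]1[C@H]2C[C@](O)(C(=O)O2)C[C@H]1OC(=O)/C=C/c1ccc(OC(C)=O)c(OC(C)=O)c1 | intermediate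
11 | 3-O-[(E)-caffeoyl]-4-O-[(E)-p-coumaroyl]-(−)-quinic acid | O=C(/C=C/c1ccc(O)cc1)O[C@H]1[C@H](O)C[C@](O)(C(=O)O)C[C@H]1OC(=O)/C=C/c1ccc(O)c(O)c1 | target

**Totals**
Total step count: 7. Longest linear sequence: 6 steps (caffeic acid, steps 2–7); the quinic acid branch joins at step 4 after one step.

**Steps most likely to fail**

Step 6 (Proposed new method). The alkoxycarbonyl radical may lose CO2 or dimerise before it adds, the styrene may oligomerise, or the benzylic cation may be captured by a nucleophile in place of eliminating. The fallback uses known chemistry and forms the O4–C(=O) ester bond instead. It sets out from 6, bypassing 8. Commercial (E)-4-acetoxycinnamic acid F1 is converted with oxalyl chloride and catalytic DMF in CH2Cl2 into (E)-4-acetoxycinnamoyl chloride F2. F2 (limiting amount) acylates the axial 4-OH of 6 in pyridine/CH2Cl2 with catalytic DMAP at 0 °C to rt, and the route is rejoined at 10.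

Step 4. Discrimination between the equatorial O3 and the axial O4 may be insufficient, or bis-acylation may occur. The fallback replaces inherent reactivity by tin-acetal control and sets out from 2. Bu2SnO in refluxing MeOH, followed by evaporation, should give the 3,4-O-dibutylstannylene acetal of 1,5-quinide F3 across the cis-diol. The equatorial oxygen of such an acetal is the one acylated by an acid chloride, so treatment with 5 in CH2Cl2 at 0 °C and aqueous work-up returns to the route at 6.

Step 5. The tertiary 1-OH may be acylated as well, a symmetrical dialkyl oxalate may form, or the activated oxalate may be lost by hydrolysis on work-up. The fallback installs a masked, monofunctional oxalyl unit and sets out from 6. tert-Butyl chlorooxoacetate with pyridine in CH2Cl2 at −20 °C should give the mixed oxalate 3-O-[(E)-3,4-diacetoxycinnamoyl]-4-O-(tert-butoxyoxalyl)-1,5-quinide F4, which can be chromatographed free of any over-acylated material. TFA/CH2Cl2 at rt then removes the tert-butyl group and returns to the route at 8.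

**Further compounds**
F1 | step 6 | (E)-4-acetoxycinnamic acid (purchased) | CC(=O)Oc1ccc(/C=C/C(=O)O)cc1
F2 | step 6 | (E)-4-acetoxycinnamoyl chloride | CC(=O)Oc1ccc(/C=C/C(=O)Cl)cc1
F3 | step 4 | 3,4-O-dibutylstannylene acetal of 1,5-quinide | CCCC[Sn]3(CCCC)O[C@H]1[C@H]2C[C@](O)(C(=O)O2)C[C@H]1O3
F4 | step 5 | 3-O-[(E)-3,4-diacetoxycinnamoyl]-4-O-(tert-butoxyoxalyl)-1,5-quinide | CC(C)(C)OC(=O)C(=O)O[C@H]1[C@H]2C[C@](O)(C(=O)O2)C[C@H]1OC(=O)/C=C/c1ccc(OC(C)=O)c(OC(C)=O)c1
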